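## The problem

- The target 9 is a flavone with no stereocentre, so the task is one of constitution and of keeping the oxygens apart.
- Ring A is a hexasubstituted benzene. C4a carries the C4 ketone, and C5 to C8a carry five contiguous oxygens in three states: free OH on C5 and C6, OMe on C7 and C8, and the pyranone oxygen O1 on C8a.
- Ring B is oxygenated at both positions ortho to C1' (2'-OH, 6'-OMe). This crowds C2 and makes a 2,6-disubstituted benzoyl electrophile a poor partner.
- In the open 1,3-diketone form of such a flavone, every phenol ortho to the three-carbon chain (on C8a, C5 and C2') can close on the far carbonyl. Acid, base or Lewis acid can therefore lead to three isomeric chromones (Wessely–Moser type scrambling).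
- Three methyl ethers must stay while three hydroxyls are free. A late selective demethylation would have to tell O5 and O6 from O7, O8 and O6'.
- The 5,6-catechol in this electron-rich ring is sensitive to air and base. It should be set free late and under neutral conditions.
- The same catechol is the feature the plan exploits. In the o-quinone of the C5/C6 diol of ring A, the only unsubstituted ring carbon is C8a, which is the β-carbon of both the C5=O enone and the C4 ketone and is the carbon that bears O1 of ring C, so the O1–C8a bond can be made from a C8a–H bond by oxidation.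

## Retrosynthesis

**O1–C8a (9 ⇒ 8 ⇒ 7).**
- The aryl–oxygen bond of ring C is cut, not the usual O1–C2 bond. This leads back through the acyl-o-quinone 8 to the open triol diketone 7, which differs from 9 only by H2.
- The neighbouring cut (O1–C2) needs a pentaoxygenated ring A and leaves two or three phenols competing for closure.
- The chosen cut removes one oxygen from ring A. It fixes the direction of closure by the position of the single ring-A C–H, and it delivers 5-OH and 6-OH free.
- The forward reaction must oxidise the catechol selectively. The enol oxygen on C2 must then add to C8a faster than anything else adds to 8.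

**Two O–CH2Ph bonds (7 ⇒ 6).**
- The catechol cannot be present while the chain is built with strong base, and it must not be released by acid or Lewis acid, which would cyclodehydrate the diketone.
- Benzyl ethers in 6 meet both demands, because hydrogenolysis is neutral.
- The 2'-OH needs no mask at any stage.

**C3–C4 (6 ⇒ 4 + 5).**
- The chain is cut next to ring A. Ring A then becomes the ester 4 (electrophile, one ortho substituent) and ring B the methyl ketone 5 (nucleophile).
- The neighbouring cut C2–C3 would need a 2,6-disubstituted ring-B acyl donor with a protected phenol.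
- Compound 5 is commercial and already holds the 2'-OH/6'-OMe pattern. The forward reaction is a crossed Claisen condensation of the doubly deprotonated 5.

**Three O–benzyl bonds (4 ⇒ 3).**
- One operation masks both phenols and turns the acid 3 into the acyl donor 4.
- No separate activation of the acid is then required.

**C2–O and C2–Br of the benzoic acid (3 ⇒ 2 ⇒ 1).**
- The oxygen that becomes O5 is taken off, which leads to the commercial 3,4,5-trioxygenated acid 1.
- In 1 the future O6 is already free and the future O7 and O8 are already methylated, so no methyl ether is ever cleaved in the route.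
- The forward steps must brominate 1 at C2, between OH and CO2H, and exchange the bromide of 2 for hydroxide with help from the ortho carboxylate.

## Roads not taken

**Alternative 1:** (the obvious route) cut O1–C2 and C2–C3.
- Forward: 6-hydroxy-2,3,4,5-tetramethoxyacetophenone A1 would be O-acylated with 2-(benzyloxy)-6-methoxybenzoyl chloride A2. A Baker–Venkataraman shift and acid cyclodehydration would give the 5,6,7,8-tetramethoxyflavone A3. Removal of the methyls on O5 and O6 and of the benzyl group would follow.
- A1 is itself a hexasubstituted benzene that needs several oxidation and methylation steps, and A2 is a hindered acyl donor.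
- The end game rests on two Lewis-acid demethylations next to three methyl ethers that must stay. Those conditions allow 5-hydroxyflavones with an 8-oxygen to open and re-close the other way.
- The chosen plan cleaves no methyl ether and never lets two phenols compete for closure under acid.

**Alternative 2:** cut C4–C4a, C3–C4 and O1–C2.
- Forward: a palladium-catalysed three-component carbonylative alkynylation and cyclisation of 3,4-bis(benzyloxy)-2-iodo-5,6-dimethoxyphenol A4, carbon monoxide and 1-(benzyloxy)-2-ethynyl-3-methoxybenzene A5. This would give the tribenzyl ether A6 of the target, then hydrogenolysis.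
- The union is convergent, but all difficulty moves into A4, a benzene with five oxygens and an iodine that is harder to make than ring A of the target.
- Oxidative addition into its doubly ortho-substituted, very electron-rich C–I bond should be slow.
- The ynone can also close 5-exo to an aurone, and three protecting groups are needed against two in the chosen plan.

**Alternative 3:** the para-quinone twin of the chosen plan.
- Forward: 1-(3-hydroxy-4,5-dimethoxyphenyl)-3-(2-hydroxy-6-methoxyphenyl)propane-1,3-dione A7, with one oxygen fewer than 7, would be oxidised para to its phenol (Teuber type) to the acyl-1,4-benzoquinone A8. The enol oxygen would then add to the quinone.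
- In A8 the carbonyl carbons are C6 and C8a, and the only open carbon is C5.
- Closure therefore puts the ring oxygen on the wrong side and gives the 5,8-dihydroxy-6,7-dimethoxy isomer A9.
- Correction would need a Wessely–Moser equilibration with no structural bias and with the 2'-OH as a third closing partner.
- A7 is simpler than 7, but only the ortho-quinone has the right carbon electrophilic.

Key step: step 6

Assumption: 9 has no stereocentre. The C2–C1' axis is flanked only by OH and OMe on one side and by C3–H and O1 on the other, so it is expected to rotate freely at room temperature. The request for a single enantiomer therefore needs no action.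

## Route

Step 1
Reactants: 1 3-hydroxy-4,5-dimethoxybenzoic acid
Product: 2 2-bromo-3-hydroxy-4,5-dimethoxybenzoic acid
Conditions: Br2 (1.0 equiv), NaOAc, AcOH, 15 °C to rt
Reagents that add atoms: bromine, BrBr
Why: Electrophilic aromatic bromination; C2 is ortho to the free OH and para to the 5-OMe, whereas C6 is screened by the carboxyl group and by the in-plane methyl of the 5-OMe. 3-Hydroxy-4-alkoxybenzoyl compounds are known to brominate between the OH and the carbonyl group under these conditions, and one equivalent of bromine limits a second substitution.

Step 2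
Reactants: 2 2-bromo-3-hydroxy-4,5-dimethoxybenzoic acid
Product: 3 2,3-dihydroxy-4,5-dimethoxybenzoic acid
Conditions: aq NaOH (excess), CuSO4 (cat.), N2, reflux; then cold aq HCl
Reagents that add atoms: sodium hydroxide, [Na+].[OH-]
Why: Ullmann-type copper-catalysed hydroxylation; the ortho carboxylate binds copper and speeds up exchange of the bromide, and the same reaction type turns ortho-bromophenols into catechols. The methyl ethers are inert to aqueous alkali, and exclusion of air protects the catecholate.

Step 3
Reactants: 3 2,3-dihydroxy-4,5-dimethoxybenzoic acid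
Product: 4 benzyl 2,3-bis(benzyloxy)-4,5-dimethoxybenzoate
Conditions: BnBr (3.3 equiv), K2CO3, DMF, 60 °C, N2
Reagents that add atoms: benzyl bromide, BrCc1ccccc1
Why: Williamson alkylation of both phenoxides and of the carboxylate in one operation. The benzyl ester serves directly as acyl donor in step 4, and the two ethers can later be removed without acid or base.

Step 4
Reactants: 4 benzyl 2,3-bis(benzyloxy)-4,5-dimethoxybenzoate; 5 1-(2-hydroxy-6-methoxyphenyl)ethanone
Product: 6 1-[2,3-bis(benzyloxy)-4,5-dimethoxyphenyl]-3-(2-hydroxy-6-methoxyphenyl)propane-1,3-dione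
Conditions: 5, LiHMDS (3.3 equiv), THF, −78 to 0 °C; then 4, 0 °C to rt; cold 1 M HCl
Reagents that add atoms: none
Why: Crossed Claisen condensation; 5 is deprotonated twice, so its phenol protects itself as the phenoxide, and the methyl ketone enolate attacks the non-enolisable ester 4, which has only one ortho substituent. O-acylation of the phenoxide is no dead end, since the same base then effects a Baker–Venkataraman acyl shift to 6. The third equivalent of base deprotonates 6 and makes the condensation irreversible, and the short cold quench avoids cyclodehydration.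

Step 5
Reactants: 6 1-[2,3-bis(benzyloxy)-4,5-dimethoxyphenyl]-3-(2-hydroxy-6-methoxyphenyl)propane-1,3-dione
Product: 7 1-(2,3-dihydroxy-4,5-dimethoxyphenyl)-3-(2-hydroxy-6-methoxyphenyl)propane-1,3-dione
Conditions: H2 (1 atm), 10% Pd/C, EtOAc, rt; filtered under N2 and used at once
Reagents that add atoms: none
Why: Hydrogenolysis of aryl benzyl ethers under neutral conditions, to which the enolised diketone, the aryl ketones and the methyl ethers are inert at 1 atm. No acid or base is present that could close the diketone through the C5 or the 2' phenol.

Step 6
Reactants: 7 1-(2,3-dihydroxy-4,5-dimethoxyphenyl)-3-(2-hydroxy-6-methoxyphenyl)propane-1,3-dione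
Product: 9 5,6,2'-trihydroxy-7,8,6'-trimethoxyflavone, via acyl-o-benzoquinone 8 (not isolated)
Conditions: graphite anode, Pt cathode, undivided cell, potential held just past the first anodic wave of 7 (about 2 F/mol), MeCN–aq NaOAc/AcOH buffer (pH about 6) 3:1, about 5 mM, N2, rt
Reagents that add atoms: none
Why: Proposed new method: the catechol of 7 is by far its most easily oxidised group (ring B is an acyl-deactivated resorcinol monoether), so the anode should take two electrons and two protons from O5–H and O6–H and give the acyl-o-quinone 8 while protons are reduced to hydrogen at the cathode. In 8 the only hydrogen-bearing ring carbon, C8a, is the β-carbon of both the C5=O enone and the C4 ketone, and after rotation about C3–C4 the enol(ate) oxygen on C2 reaches it in a 6-endo-trig oxa-Michael addition that closes ring C through the O1–C8a bond. Loss of the C8a proton re-aromatises ring A and returns the two quinone oxygens as free 5-OH and 6-OH, so 9 forms directly and the net change is loss of H2. The closest known reaction type is the anodic oxidation of catechols in buffered aqueous acetonitrile followed by Michael addition of a nucleophile, including the enol-oxygen closure onto the quinone that ends the catechol/1,3-diketone benzofuran synthesis and the oxidative lactonisation of dihydroxycinnamic acids to dihydroxycoumarins; new is its use for the O1–C8a bond of a flavone. No stereocentre is formed. The regioselectivity of closure is structural: attack by C3 would give a four-membered ring, attack by the 2'-OH an eight-membered ring, addition of the enol oxygen to C5=O is only a reversible hemiketalisation, and C7 and C8 are blocked by methoxy groups. High dilution and a potential kept close to the catechol wave should hold back intermolecular C-addition and oxidation of the enol or of ring B.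

## Compound list

1 | 3-hydroxy-4,5-dimethoxybenzoic acid | COc1cc(C(=O)O)cc(O)c1OC | starting material
2 | 2-bromo-3-hydroxy-4,5-dimethoxybenzoic acid | COc1cc(C(=O)O)c(Br)c(O)c1OC | intermediate
3 | 2,3-dihydroxy-4,5-dimethoxybenzoic acid | COc1cc(C(=O)O)c(O)c(O)c1OC | intermediate
4 | benzyl 2,3-bis(benzyloxy)-4,5-dimethoxybenzoate | COc1cc(C(=O)OCc2ccccc2)c(OCc2ccccc2)c(OCc2ccccc2)c1OC | intermediate
5 | 1-(2-hydroxy-6-methoxyphenyl)ethanone (2'-hydroxy-6'-methoxyacetophenone) | CC(=O)c1c(O)cccc1OC | starting material
6 | 1-[2,3-bis(benzyloxy)-4,5-dimethoxyphenyl]-3-(2-hydroxy-6-methoxyphenyl)propane-1,3-dione | COc1cc(C(=O)CC(=O)c2c(O)cccc2OC)c(OCc2ccccc2)c(OCc2ccccc2)c1OC | intermediate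
7 | 1-(2,3-dihydroxy-4,5-dimethoxyphenyl)-3-(2-hydroxy-6-methoxyphenyl)propane-1,3-dione | COc1cc(C(=O)CC(=O)c2c(O)cccc2OC)c(O)c(O)c1OC | intermediate
8 | 3-[3-(2-hydroxy-6-methoxyphenyl)-3-oxopropanoyl]-5,6-dimethoxycyclohexa-3,5-diene-1,2-dione | COC1=C(OC)C(=O)C(=O)C(C(=O)CC(=O)c2c(O)cccc2OC)=C1 | intermediate
9 | 5,6,2'-trihydroxy-7,8,6'-trimethoxyflavone (no stereocentre) | COc1cccc(O)c1-c1cc(=O)c2c(O)c(O)c(OC)c(OC)c2o1 | target

## Step count and risks

Total step count: 6. Longest linear sequence: 6 steps (1 → 2 → 3 → 4 → 6 → 7 → 9). Compound 5 enters as bought in step 4.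

**Step 6 (key step, proposed new method).**
- The oxidation potential of the product catechol should lie close to that of 7, so over-oxidation of the product is likely. Slow attack of water or acetate on quinone-level material may follow. A reductive work-up reverses the over-oxidation but not the solvolysis.
- Intermolecular Michael addition of the nucleophilic C3 of a second molecule to the quinone is the normal course of such electrolyses. Only dilution holds it back.
- Cyclodehydration of 7 through its C5 or 2' phenol before oxidation would drain the substrate.
- The fallback uses known chemistry, sets out from 4 and returns at 9. It replaces the C8a–H bond by C8a–Br and the oxidation by a copper-catalysed coupling.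
- Saponification (LiOH, aq THF) gives 2,3-bis(benzyloxy)-4,5-dimethoxybenzoic acid F1.
- Bromination of the only free ring position (NBS, MeCN, dark) gives 2,3-bis(benzyloxy)-6-bromo-4,5-dimethoxybenzoic acid F2.
- Oxalyl chloride gives 2,3-bis(benzyloxy)-6-bromo-4,5-dimethoxybenzoyl chloride F3.
- C-acylation of doubly lithiated 5 gives 1-[2,3-bis(benzyloxy)-6-bromo-4,5-dimethoxyphenyl]-3-(2-hydroxy-6-methoxyphenyl)propane-1,3-dione F4.
- Intramolecular Ullmann-type O-arylation of the enolate (CuI, 1,10-phenanthroline, K2CO3, DMF) gives 5,6-bis(benzyloxy)-2-(2-hydroxy-6-methoxyphenyl)-7,8-dimethoxychromen-4-one F5. This reaction is known for 1-(2-haloaryl)-1,3-diketones.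
- Hydrogenolysis of F5 gives 9.

**Step 1.**
- Regiocontrol may be lost through attack at C6, para to the phenol, or a second bromination may occur. Both open positions are activated by one OH and one OMe, and the preference for C2 rests on analogy and sterics.
- The fallback sets out from 1 and returns at 3. It uses a reaction that is ortho-specific by mechanism.
- Fischer esterification gives methyl 3-hydroxy-4,5-dimethoxybenzoate F6.
- Magnesium-mediated formylation (MgCl2, Et3N, paraformaldehyde) gives methyl 2-formyl-3-hydroxy-4,5-dimethoxybenzoate F7. It can only reach C2, because the other ortho position carries OMe.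
- Dakin oxidation gives methyl 2,3-dihydroxy-4,5-dimethoxybenzoate F8, and saponification under nitrogen gives 3.

**Step 2.**
- Hydrodebromination, diaryl ether formation between two substrate molecules, and copper- or air-induced oxidation of the very electron-rich catecholate in hot alkali are the likely losses.
- The fallback sets out from 2 and returns at 4. It never exposes a free catechol.
- Alkylation of 2 (BnBr, K2CO3) gives benzyl 3-(benzyloxy)-2-bromo-4,5-dimethoxybenzoate F9.
- Copper- or palladium-catalysed C–O coupling of F9 with benzyl alcohol (Cs2CO3) gives 4 directly. Ester exchange is degenerate in this step.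

**Step 4.**
- Acylation by the electron-rich, ortho-substituted ester may be slow. Retro-Claisen cleavage on long exposure to base may then limit conversion.
- The fallback sets out from 4 and returns at 6. It makes the C–C bond intramolecularly.
- Saponification gives 2,3-bis(benzyloxy)-4,5-dimethoxybenzoic acid F1 (the acid of the step 6 fallback).
- Oxalyl chloride gives 2,3-bis(benzyloxy)-4,5-dimethoxybenzoyl chloride F10.
- O-acylation of 5 in pyridine gives 2-acetyl-3-methoxyphenyl 2,3-bis(benzyloxy)-4,5-dimethoxybenzoate F11.
- A Baker–Venkataraman rearrangement (KOH, pyridine) on the ring-B phenol gives 6.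

## Further compounds

F1 | step 6 | 2,3-bis(benzyloxy)-4,5-dimethoxybenzoic acid | COc1cc(C(=O)O)c(OCc2ccccc2)c(OCc2ccccc2)c1OC
F2 | step 6 | 2,3-bis(benzyloxy)-6-bromo-4,5-dimethoxybenzoic acid | COc1c(Br)c(C(=O)O)c(OCc2ccccc2)c(OCc2ccccc2)c1OC
F3 | step 6 | 2,3-bis(benzyloxy)-6-bromo-4,5-dimethoxybenzoyl chloride | COc1c(Br)c(C(=O)Cl)c(OCc2ccccc2)c(OCc2ccccc2)c1OC
F4 | step 6 | 1-[2,3-bis(benzyloxy)-6-bromo-4,5-dimethoxyphenyl]-3-(2-hydroxy-6-methoxyphenyl)propane-1,3-dione | COc1c(Br)c(C(=O)CC(=O)c2c(O)cccc2OC)c(OCc2ccccc2)c(OCc2ccccc2)c1OC
F5 | step 6 | 5,6-bis(benzyloxy)-2-(2-hydroxy-6-methoxyphenyl)-7,8-dimethoxychromen-4-one | COc1cccc(O)c1-c1cc(=O)c2c(OCc3ccccc3)c(OCc3ccccc3)c(OC)c(OC)c2o1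
F6 | step 1 | methyl 3-hydroxy-4,5-dimethoxybenzoate | COc1cc(C(=O)OC)cc(O)c1OC
F7 | step 1 | methyl 2-formyl-3-hydroxy-4,5-dimethoxybenzoate | COc1cc(C(=O)OC)c(C=O)c(O)c1OC
F8 | step 1 | methyl 2,3-dihydroxy-4,5-dimethoxybenzoate | COc1cc(C(=O)OC)c(O)c(O)c1OC
F9 | step 2 | benzyl 3-(benzyloxy)-2-bromo-4,5-dimethoxybenzoate | COc1cc(C(=O)OCc2ccccc2)c(Br)c(OCc2ccccc2)c1OC
F10 | step 4 | 2,3-bis(benzyloxy)-4,5-dimethoxybenzoyl chloride | COc1cc(C(=O)Cl)c(OCc2ccccc2)c(OCc2ccccc2)c1OC
F11 | step 4 | 2-acetyl-3-methoxyphenyl 2,3-bis(benzyloxy)-4,5-dimethoxybenzoate | COc1cc(C(=O)Oc2cccc(OC)c2C(C)=O)c(OCc2ccccc2)c(OCc2ccccc2)c1OC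
A1 | alternative 1 | 6-hydroxy-2,3,4,5-tetramethoxyacetophenone | CC(=O)c1c(O)c(OC)c(OC)c(OC)c1OC
A2 | alternative 1 | 2-(benzyloxy)-6-methoxybenzoyl chloride | COc1cccc(OCc2ccccc2)c1C(=O)Cl
A3 | alternative 1 | 2-[2-(benzyloxy)-6-methoxyphenyl]-5,6,7,8-tetramethoxychromen-4-one | COc1cccc(OCc2ccccc2)c1-c1cc(=O)c2c(OC)c(OC)c(OC)c(OC)c2o1
A4 | alternative 2 | 3,4-bis(benzyloxy)-2-iodo-5,6-dimethoxyphenol | COc1c(O)c(I)c(OCc2ccccc2)c(OCc2ccccc2)c1OC
A5 | alternative 2 | 1-(benzyloxy)-2-ethynyl-3-methoxybenzene | C#Cc1c(OC)cccc1OCc1ccccc1
A6 | alternative 2 | 5,6-bis(benzyloxy)-2-[2-(benzyloxy)-6-methoxyphenyl]-7,8-dimethoxychromen-4-one | COc1cccc(OCc2ccccc2)c1-c1cc(=O)c2c(OCc3ccccc3)c(OCc3ccccc3)c(OC)c(OC)c2o1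
A7 | alternative 3 | 1-(3-hydroxy-4,5-dimethoxyphenyl)-3-(2-hydroxy-6-methoxyphenyl)propane-1,3-dione | COc1cc(C(=O)CC(=O)c2c(O)cccc2OC)cc(O)c1OC
A8 | alternative 3 | 2-[3-(2-hydroxy-6-methoxyphenyl)-3-oxopropanoyl]-5,6-dimethoxycyclohexa-2,5-diene-1,4-dione | COC1=C(OC)C(=O)C(C(=O)CC(=O)c2c(O)cccc2OC)=CC1=O
A9 | alternative 3 | 5,8-dihydroxy-2-(2-hydroxy-6-methoxyphenyl)-6,7-dimethoxychromen-4-one | COc1cccc(O)c1-c1cc(=O)c2c(O)c(OC)c(OC)c(O)c2o1
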